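The data come from a simulation with constants of no real substance; noise was put on by code.

| setting | east | flask |
|---|---|---|
| substrate | 0.050 M | 0.050 M |
| coupling partner | 1.5 equiv | 1.50 equiv |
| temperature | 25 °C | 25 °C |
| remark | the very flask that is asked about, followed so far |  |
| time |  | 1.0 h |

east run (percent of the substrate charged)

| time / min | target / % | substrate / % |
|---|---|---|
| 6.00 | 29.0 | 43.2 |
| 15.0 | 53.3 | 18.2 |
| 20.0 | 58.1 | 11.1 |
| 30.0 | 63.7 | 6.0 |
| 40.0 | 65.6 | 3.0 |
| 50.0 | 66.9 | 0.5 |

(each reading ± 1 percentage point)

- the volume of additions can be left aside
- the earlier runs do not show what temperature does; that part of a forecast is a guess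
- a reading or a percentage of target counts all its forms, free or not

- alpha: at 1.0 h add coupling partner, 100% of the amount charged, then wait 2.0 h
- eta: at 1.0 h raise the temperature by 10 K, then wait 2.0 h
- zeta: at 1.0 h take out 90% of the released group then present, then wait 2.0 h
- beta: change nothing and wait 2.0 h more

* target, in percent of the substrate first charged, at 1.0 h
* the remedy with the largest gain of target, or "none" below 2 percentage points (alpha / eta / zeta / beta / none)
* target present, in percent of the substrate first charged, after alpha
* target present, in percent of the substrate first charged, after eta

- The constant that matters here is a share, but start with a time constant, as you would on any decay. Between 20.0 min and 40.0 min the substrate of the east run falls with a mean rate constant k, its fractional loss per minute, of 0.0654 min⁻¹, and that carries it to 0.811% at 1.0 h.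
- The objection: k is a mean, and the decay is not truly exponential if each reacting substrate uses one coupling partner. On that count the partner drifts from 0.611 to 0.530 per substrate charged over that stretch, so the stretch is close to pseudo-first-order, and the next constant prices the remaining error.
- From the readings at 30.0 min, 40.0 min and 50.0 min, pooled as a mean, you get 0.675 for s, the yield share: target present per substrate reacted.
- The objection: at 6.00 min the same ratio reads 0.511, lower than s, so the share is not constant and something stands between substrate and target early on. But it reads 0.678 at 30.0 min and 0.672 at 50.0 min, so at a scatter of 1 percentage point the late readings show no further climb.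
- So my estimate for 1.0 h is s times the reacted substrate, 67.0%. The substrate I reckon as remaining is worth 0.55 points of target, less than the scatter, so I leave the drift in k aside.
- On that same figure I expect alpha and beta to gain less than the 2 points margin, as long as s holds. In this flask substrate is the limiting reagent, with 1.50 equiv of coupling partner charged.
- The last doubt: s leaves 0.325 of the reacted substrate elsewhere. If that remainder can return, s itself can move, and readings at one temperature cannot show it. I commit to none, with eta as the open risk.
- The forecast says 67.3% now, 67.6% after alpha, 67.3% after eta, and best none; its figure for now is a little higher than my estimate. On eta it reasons: “Heating cannot create target without substrate”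

- The flask holds 66.6% at 1.0 h, and the best remedy is eta: it gives 73.4%, a gain of 6.8 points, while alpha gives 66.7%, a gain of 0.091 points.

    intermediate ⇌ isomer of the product (K = 36.0, k = 0.00270 s⁻¹, Ea = 76.0 kJ mol⁻¹, ΔH = −74.0 kJ mol⁻¹)
    intermediate ⇌ target (K = 3.00, k = 0.00620 s⁻¹, Ea = 75.0 kJ mol⁻¹, ΔH = −49.0 kJ mol⁻¹)
    substrate + coupling partner → intermediate + released group (k = 0.0410 M⁻¹ s⁻¹, Ea = 69.0 kJ mol⁻¹)
    crystals ⇌ target, rate k4*(cs4 - [target]) while solid is left; crystals form when [target] > cs4 (solubility = 1.40 mM, k = 0.110 s⁻¹)
    (constants at 25 °C)

- At 1.0 h the flask also holds 31.5% as isomer of the product. Without any remedy, s times the reacted substrate of this flask gives 67.0%. In the neighbour flask, the same but with 0.380 equiv of coupling partner, 62% of the substrate is still there at 1.0 h, so s gives 25.6%, and that flask holds 21.6%.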